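## Retrosynthetic overview

1. (−)-Pipoxide 12 ⇐ epoxy diol 11 by site-selective benzoylation of the allylic C3–OH; 11 ⇐ acetonide 10.
2. Key disconnection of 10: the C1–C6 bond and the C6–O bond are made together by an intramolecular allylsulfonium-ylide/ketone epoxy-annulation of acyclic keto sulfide 6 (cyclohexene and oxirane in one operation).
3. 6 ⇐ ester 4 (LiCH2Cl, then benzoate SN2) ⇐ aldehyde 3 + β-phenylthio ylide (Z-Wittig) ⇐ L-tartrate acetonide 1.
4. C2 and C3 come unchanged from L-tartaric acid; C1 and C6 are set in the annulation under control of the trans-dioxolane.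
5. Ring order: dioxolane (bought) → cyclohexene + epoxide simultaneously (step 4) → dioxolane removed (step 5).

Assumption: ring atoms are numbered C1 (epoxide carbon bearing CH2OBz), C2 (CHOH), C3 (CHOBz), C4=C5, C6 (epoxide CH); the given SMILES is (1R,2R,3S,6S) and is taken as (−)-pipoxide.

## Route

Step 1
Reactants: 1 dimethyl (4R,5R)-2,2-dimethyl-1,3-dioxolane-4,5-dicarboxylate
Product: 2 methyl (4R,5S)-5-(hydroxymethyl)-2,2-dimethyl-1,3-dioxolane-4-carboxylate
Conditions: NaBH4 (0.6 equiv), MeOH, −10 → 0 °C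
Reagents that add atoms: none
Why: Chemoselective partial ester reduction: the α-alkoxy-activated methyl ester is reduced by NaBH4 in MeOH and sub-stoichiometric hydride at low temperature stops mainly at the mono-alcohol (diol and recovered 1 are separable, 1 is recycled); no stereocentre is touched.

Step 2
Reactants: 2 methyl (4R,5S)-5-(hydroxymethyl)-2,2-dimethyl-1,3-dioxolane-4-carboxylate
Product: 4 methyl (4R,5S)-2,2-dimethyl-5-[(1Z)-3-(phenylsulfanyl)prop-1-en-1-yl]-1,3-dioxolane-4-carboxylate, via aldehyde 3 (not isolated)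
Conditions: IBX, EtOAc, 75 °C, filter and concentrate; then CH2=CHPPh3Br + PhSNa (THF, 0 °C), crude 3 added at −78 → 20 °C
Reagents that add atoms: vinyltriphenylphosphonium bromide C=C[P+](c1ccccc1)(c1ccccc1)c1ccccc1.[Br-]; sodium thiophenolate [Na+].[S-]c1ccccc1
Why: IBX oxidation gives the trans (epimerisation-proof) α-alkoxy aldehyde, thiolate adds to the vinylphosphonium salt to give a non-stabilised β-thio ylide (Schweizer-type ylide generation), and its lithium-free, kinetically controlled Wittig reaction gives the Z-alkene (minor E isomer removed by chromatography) that later lets C6 reach C1.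

Step 3
Reactants: 4 methyl (4R,5S)-2,2-dimethyl-5-[(1Z)-3-(phenylsulfanyl)prop-1-en-1-yl]-1,3-dioxolane-4-carboxylate
Product: 6 2-{(4R,5S)-2,2-dimethyl-5-[(1Z)-3-(phenylsulfanyl)prop-1-en-1-yl]-1,3-dioxolan-4-yl}-2-oxoethyl benzoate, via chloromethyl ketone 5 (not isolated)
Conditions: ICH2Cl, MeLi·LiBr, THF/Et2O, −78 °C; AcOH, −78 °C; evaporate; then PhCO2Na, DMF, 20 °C
Reagents that add atoms: chloroiodomethane ClCI; sodium benzoate [Na+].[O-]C(=O)c1ccccc1
Why: Halomethyllithium homologation of an ester: LiCH2Cl generated in situ adds once because the carbonyl is only released on the acidic quench at −78 °C, and the resulting α-chloroketone undergoes fast SN2 substitution by benzoate; the α-stereocentre sits in the thermodynamically preferred trans-dioxolane and is not scrambled.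

Step 4
Reactants: 6 2-{(4R,5S)-2,2-dimethyl-5-[(1Z)-3-(phenylsulfanyl)prop-1-en-1-yl]-1,3-dioxolan-4-yl}-2-oxoethyl benzoate
Product: 10 acetonide (2,3-O-isopropylidene derivative) of [(1R,2R,3S,6S)-2,3-dihydroxy-7-oxabicyclo[4.1.0]hept-4-en-1-yl]methyl benzoate, via sulfonium triflate 7 (not isolated), via sulfonium allylide 8 (not isolated), via betaine 9 (not isolated)
Conditions: MeOTf (1.1 equiv), CH2Cl2, 0 → 20 °C; then MeCN (0.01 M), Cs2CO3 (2 equiv), 0 → 20 °C
Reagents that add atoms: none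
Why: Proposed new method: S-methylation gives the allylic sulfonium salt, carbonate removes the doubly activated allylic S–CH2 proton, the ylide α-carbon adds 6-exo to the electrophilic α,α'-dioxygenated ketone (reversibly) and the alkoxide displaces PhSMe to close the oxirane, so cyclohexene and epoxide form in one operation; the trans-fused dioxolane locks the half-chair with O–C2 equatorial, so only the betaine with axial O⁻ on C1 (cis to O–C2) and anti-periplanar axial S⁺ on C6 can ring-close, which sets C1 and C6 with the epoxide syn to O–C2 and anti to O–C3; closest known chemistry is the Corey–Chaykovsky vinyl-epoxide synthesis with allylsulfonium ylides and intramolecular sulfur-ylide epoxy-annulations.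

Step 5
Reactants: 10 acetonide of [(1R,2R,3S,6S)-2,3-dihydroxy-7-oxabicyclo[4.1.0]hept-4-en-1-yl]methyl benzoate
Product: 11 [(1R,2R,3S,6S)-2,3-dihydroxy-7-oxabicyclo[4.1.0]hept-4-en-1-yl]methyl benzoate
Conditions: AcOH/H2O 4:1, 20 °C
Reagents that add atoms: none
Why: Acid-catalysed acetal hydrolysis: the strained trans-fused dioxolane on the cyclohexene cleaves under conditions mild enough for the oxygen-deactivated vinyl epoxide and the primary benzoate; no stereocentre changes.

Step 6
Reactants: 11 [(1R,2R,3S,6S)-2,3-dihydroxy-7-oxabicyclo[4.1.0]hept-4-en-1-yl]methyl benzoate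
Product: 12 (−)-pipoxide = [(1R,2R,3S,6S)-3-(benzoyloxy)-2-hydroxy-7-oxabicyclo[4.1.0]hept-4-en-1-yl]methyl benzoate
Conditions: BzCl (1.05 equiv), pyridine, CH2Cl2, −40 → −20 °C
Reagents that add atoms: benzoyl chloride O=C(Cl)c1ccccc1
Why: Kinetic site-selective O-acylation: the allylic C3–OH (next to sp2 C4) reacts faster than the C2–OH, which is neopentyl-like (next to quaternary C1) and hydrogen-bonded to the cis epoxide oxygen; configuration is retained.

## Compound list

1 | dimethyl (4R,5R)-2,2-dimethyl-1,3-dioxolane-4,5-dicarboxylate (dimethyl 2,3-O-isopropylidene-L-tartrate) | COC(=O)[C@@H]1OC(C)(C)O[C@H]1C(=O)OC | starting material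
2 | methyl (4R,5S)-5-(hydroxymethyl)-2,2-dimethyl-1,3-dioxolane-4-carboxylate | COC(=O)[C@@H]1OC(C)(C)O[C@H]1CO | intermediate
3 | methyl (4R,5R)-5-formyl-2,2-dimethyl-1,3-dioxolane-4-carboxylate | COC(=O)[C@@H]1OC(C)(C)O[C@H]1C=O | intermediate (not isolated)
4 | methyl (4R,5S)-2,2-dimethyl-5-[(1Z)-3-(phenylsulfanyl)prop-1-en-1-yl]-1,3-dioxolane-4-carboxylate | COC(=O)[C@@H]1OC(C)(C)O[C@H]1/C=C\CSc1ccccc1 | intermediate
5 | 2-chloro-1-{(4R,5S)-2,2-dimethyl-5-[(1Z)-3-(phenylsulfanyl)prop-1-en-1-yl]-1,3-dioxolan-4-yl}ethan-1-one | ClCC(=O)[C@@H]1OC(C)(C)O[C@H]1/C=C\CSc1ccccc1 | intermediate (not isolated)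
6 | 2-{(4R,5S)-2,2-dimethyl-5-[(1Z)-3-(phenylsulfanyl)prop-1-en-1-yl]-1,3-dioxolan-4-yl}-2-oxoethyl benzoate | O=C(OCC(=O)[C@@H]1OC(C)(C)O[C@H]1/C=C\CSc1ccccc1)c1ccccc1 | intermediate
7 | S-methylsulfonium triflate of 6 (methyl and phenyl on S⁺, both S-epimers) | O=C(OCC(=O)[C@@H]1OC(C)(C)O[C@H]1/C=C\C[S+](C)c1ccccc1)c1ccccc1.[O-]S(=O)(=O)C(F)(F)F | intermediate (not isolated)
8 | sulfonium allylide: 7 deprotonated at the S–CH2 carbon | O=C(OCC(=O)[C@@H]1OC(C)(C)O[C@H]1/C=C\[CH-][S+](C)c1ccccc1)c1ccccc1 | intermediate (not isolated)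
9 | betaine: cyclised zwitterion with O⁻ on C1 (cis to O–C2) and methyl(phenyl)sulfonio on C6 (trans to O⁻) | O=C(OC[C@]1([O-])[C@H]([S+](C)c2ccccc2)C=C[C@@H]2OC(C)(C)O[C@@H]12)c1ccccc1 | intermediate (not isolated)
10 | acetonide (2,3-O-isopropylidene derivative, trans-fused dioxolane) of 11 | O=C(OC[C@]12O[C@H]1C=C[C@@H]3OC(C)(C)O[C@@H]23)c1ccccc1 | intermediate
11 | [(1R,2R,3S,6S)-2,3-dihydroxy-7-oxabicyclo[4.1.0]hept-4-en-1-yl]methyl benzoate | O=C(OC[C@]12O[C@H]1C=C[C@H](O)[C@H]2O)c1ccccc1 | intermediate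
12 | (−)-pipoxide, [(1R,2R,3S,6S)-3-(benzoyloxy)-2-hydroxy-7-oxabicyclo[4.1.0]hept-4-en-1-yl]methyl benzoate | O=C(OC[C@]12O[C@H]1C=C[C@H](OC(=O)c1ccccc1)[C@H]2O)c1ccccc1 | target

## Step count and risks

Total step count: 6. Longest linear sequence: 6 steps (from 1).

Three steps most likely to fail:

**Step 4 (epoxy-annulation).** Risks are Sommelet–Hauser or [2,3] rearrangement of the ylide, elimination of the C3 oxygen from the allyl anion, or a betaine that does not close. The fallback builds the two rings one after the other. It sets out from aldehyde 3 and comes back at 10. Methylenation of 3 with Ph3P=CH2 gives methyl (4R,5S)-5-ethenyl-2,2-dimethyl-1,3-dioxolane-4-carboxylate F1. LiCH2Cl as in step 3 gives 2-chloro-1-[(4R,5S)-5-ethenyl-2,2-dimethyl-1,3-dioxolan-4-yl]ethan-1-one F2, and sodium benzoate gives 2-[(4R,5S)-5-ethenyl-2,2-dimethyl-1,3-dioxolan-4-yl]-2-oxoethyl benzoate F3. An intermolecular Corey–Chaykovsky reaction with the allylide from S-allyltetrahydrothiophenium bromide and KOtBu (THF, −78 °C) passes through the alkoxide/tetrahydrothiophenium betaine F4 and gives [(2S,3S)-3-ethenyl-2-[(4R,5S)-5-ethenyl-2,2-dimethyl-1,3-dioxolan-4-yl]oxiran-2-yl]methyl benzoate F5, isolated by chromatography. Ring-closing metathesis (Grubbs II, CH2Cl2, 40 °C) closes the cyclohexene to 10; only the oxirane isomer with the vinyl group cis to the dioxolanyl arm can cyclise.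

**Step 5 (acetonide hydrolysis next to the vinyl epoxide).** The fallback replaces the acid-labile acetal by a fluoride-labile tether before the epoxide exists. It sets out from 6 and comes back at 11. Aqueous TFA (CH2Cl2, 0 °C) on 6 gives (3R,4S,5Z)-3,4-dihydroxy-2-oxo-7-(phenylsulfanyl)hept-5-en-1-yl benzoate F6. TIPDSCl2 and imidazole (DMF) give its cyclic 3,4-O-(1,1,3,3-tetraisopropyldisiloxane-1,3-diyl) derivative F7, whose seven-membered ring again enforces a gauche, diequatorial O–C–C–O. The step 4 conditions are then applied: MeOTf gives the S-methylsulfonium triflate F8, Cs2CO3 gives the sulfonium allylide F9, and this closes through the betaine F10 to the disiloxanediyl-protected epoxide F11. Buffered fluoride (TBAF/AcOH, THF, 0 °C) releases diol 11.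

**Step 6 (site-selective benzoylation).** The fallback ties the two hydroxyls together and differentiates them on ring opening. It sets out from 11 and comes back at 12. Trimethyl orthobenzoate with catalytic CSA (CH2Cl2, 20 °C) converts 11 into the trans-fused cyclic orthobenzoate (2,3-O-(α-methoxybenzylidene) derivative of 11, both configurations at the orthoester carbon) F12. Brief treatment with dilute aqueous AcOH opens it to the hydroxy benzoate. Collapse of the hemiorthoester should expel the more hindered and more acidic C2 oxygen, leaving the benzoate on C3, which is 12.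

## Further compounds

F1 | step 4 | methyl (4R,5S)-5-ethenyl-2,2-dimethyl-1,3-dioxolane-4-carboxylate | COC(=O)[C@@H]1OC(C)(C)O[C@H]1C=C
F2 | step 4 | 2-chloro-1-[(4R,5S)-5-ethenyl-2,2-dimethyl-1,3-dioxolan-4-yl]ethan-1-one | ClCC(=O)[C@@H]1OC(C)(C)O[C@H]1C=C
F3 | step 4 | 2-[(4R,5S)-5-ethenyl-2,2-dimethyl-1,3-dioxolan-4-yl]-2-oxoethyl benzoate | O=C(OCC(=O)[C@@H]1OC(C)(C)O[C@H]1C=C)c1ccccc1
F4 | step 4 | betaine from F3 and the S-allyltetrahydrothiophenium ylide (alkoxide on the former ketone carbon, tetrahydrothiophenium on the adjacent allylic carbon) | O=C(OC[C@]([O-])([C@@H](C=C)[S+]1CCCC1)[C@@H]1OC(C)(C)O[C@H]1C=C)c1ccccc1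
F5 | step 4 | [(2S,3S)-3-ethenyl-2-[(4R,5S)-5-ethenyl-2,2-dimethyl-1,3-dioxolan-4-yl]oxiran-2-yl]methyl benzoate | O=C(OC[C@@]1(O[C@H]1C=C)[C@@H]1OC(C)(C)O[C@H]1C=C)c1ccccc1
F6 | step 5 | (3R,4S,5Z)-3,4-dihydroxy-2-oxo-7-(phenylsulfanyl)hept-5-en-1-yl benzoate | O=C(OCC(=O)[C@H](O)[C@@H](O)/C=C\CSc1ccccc1)c1ccccc1
F7 | step 5 | 3,4-O-(1,1,3,3-tetraisopropyldisiloxane-1,3-diyl) derivative of F6 | O=C(OCC(=O)[C@@H]1O[Si](C(C)C)(C(C)C)O[Si](C(C)C)(C(C)C)O[C@H]1/C=C\CSc1ccccc1)c1ccccc1
F8 | step 5 | S-methylsulfonium triflate of F7 | O=C(OCC(=O)[C@@H]1O[Si](C(C)C)(C(C)C)O[Si](C(C)C)(C(C)C)O[C@H]1/C=C\C[S+](C)c1ccccc1)c1ccccc1.[O-]S(=O)(=O)C(F)(F)F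
F9 | step 5 | sulfonium allylide from F8 | O=C(OCC(=O)[C@@H]1O[Si](C(C)C)(C(C)C)O[Si](C(C)C)(C(C)C)O[C@H]1/C=C\[CH-][S+](C)c1ccccc1)c1ccccc1
F10 | step 5 | cyclised betaine from F9 (O⁻ on C1 cis to O–C2, sulfonio on C6 trans to O⁻) | O=C(OC[C@]1([O-])[C@H]([S+](C)c2ccccc2)C=C[C@@H]2O[Si](C(C)C)(C(C)C)O[Si](C(C)C)(C(C)C)O[C@@H]12)c1ccccc1
F11 | step 5 | 2,3-O-(1,1,3,3-tetraisopropyldisiloxane-1,3-diyl) derivative of 11 | O=C(OC[C@]12O[C@H]1C=C[C@@H]3O[Si](C(C)C)(C(C)C)O[Si](C(C)C)(C(C)C)O[C@@H]23)c1ccccc1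
F12 | step 6 | cyclic orthobenzoate of 11 (2,3-O-(α-methoxybenzylidene) derivative, both configurations at the orthoester carbon) | O=C(OC[C@]12O[C@H]1C=C[C@@H]3OC(OC)(c4ccccc4)O[C@@H]23)c1ccccc1
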